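## Retrosynthetic overview

- Sarothralin is cut at the methylene bridge into the aryl prenyl ether, the acylfilicinic acid norflavesone and a one-carbon unit, joined last by Mannich reaction, amine loss and Michael addition.
- The aryl prenyl ether is cut at the allyl C–O bond (key step): 2,4,6-trihydroxybenzophenone plus a tertiary allyl carbonate, joined by a new chelation-directed copper SN2′ etherification that puts the prenyl group on an ortho oxygen.
- The benzophenone and the isobutyrophenone both come from Friedel–Crafts acylation of phloroglucinol; norflavesone follows by dearomative gem-dimethylation.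
- No ring is built: both six-membered rings are carried in from phloroglucinol, the second made non-aromatic by the double C-methylation.

Assumption: the target has no stereocentre and no stereogenic double bond (the SMILES shows one of several equivalent enol tautomers), so no stereocontrol is needed; the tertiary carbonate is taken as a purchased reagent (otherwise one flask from 2-methylbut-3-en-2-ol and Boc2O).

## Route

Step 1
Reactants: 1 phloroglucinol (benzene-1,3,5-triol); 2 benzoyl chloride
Product: 3 2,4,6-trihydroxybenzophenone
Conditions: AlCl3 (3.5 equiv), PhNO2, 65 °C; then ice/aq. HCl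
Reagents that add atoms: none
Why: Friedel–Crafts C-acylation of the symmetric triol (any O-benzoate undergoes Fries rearrangement under the same conditions), and the new ketone deactivates the ring against a second acylation.

Step 2
Reactants: 3 2,4,6-trihydroxybenzophenone (1.5 equiv, excess recovered); 4 tert-butyl (2-methylbut-3-en-2-yl) carbonate (1.0 equiv)
Product: 5 [2,4-dihydroxy-6-(3-methylbut-2-enyloxy)phenyl](phenyl)methanone
Conditions: (IPr)CuCl (5 mol%), NaOtBu (5 mol%), THF, 25 °C, Ar (IPr = 1,3-bis(2,6-diisopropylphenyl)imidazol-2-ylidene)
Reagents that add atoms: none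
Why: Proposed new method: a chelation-directed, base-free copper-catalysed SN2′ O-allylation in which (IPr)CuOtBu is protonated by 3 and settles as the three-coordinate κ2-O,O 2-acylphenolate chelate of monovalent copper (the binding mode of (IPr)Cu(acac)), so only an ortho oxygen is metal-bound; anti-SN2′ oxidative addition of the tertiary carbonate at its CH2 terminus (or the equivalent oxycupration/β-carbonate elimination) gives a σ-prenyl trivalent copper species that reductively eliminates the C–O bond to the bound phenolate oxygen, the expelled tert-butyl carbonate loses CO2 to regenerate (IPr)CuOtBu as the only base ever present, and the tertiary carbon of 4 blocks uncatalysed SN2 attack by the more acidic para hydroxyl; the closest known reaction types are copper-catalysed γ-selective allylic substitution, decarboxylative palladium allylic etherification of phenols with allyl carbonates and Ullmann-type C–O reductive elimination from trivalent copper.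

Step 3
Reactants: 1 phloroglucinol; 6 isobutyryl chloride (2-methylpropanoyl chloride)
Product: 7 2-methyl-1-(2,4,6-trihydroxyphenyl)propan-1-one
Conditions: AlCl3 (3.5 equiv), PhNO2, rt to 60 °C; then ice/aq. HCl
Reagents that add atoms: none
Why: Friedel–Crafts acylation, the standard entry to acylphloroglucinols, which stops at the mono-ketone because the chelated acyl group deactivates the ring.

Step 4
Reactants: 7 2-methyl-1-(2,4,6-trihydroxyphenyl)propan-1-one
Product: 8 norflavesone, 3,5-dihydroxy-6,6-dimethyl-2-(2-methylpropanoyl)cyclohexa-2,4-dien-1-one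
Conditions: NaOMe (3 equiv), MeI (2.5 equiv), MeOH, 0 °C to rt; then aq. HCl
Reagents that add atoms: iodomethane, CI
Why: Dearomative double C-methylation of the phloroglucinol polyanion in a protic solvent, where the second methyl enters the already methylated, most electron-rich carbon and the resulting acidic β-triketone is held as a delocalised, poorly nucleophilic anion that resists further alkylation.

Step 5
Reactants: 8 norflavesone (1.0 equiv); 5 [2,4-dihydroxy-6-(3-methylbut-2-enyloxy)phenyl](phenyl)methanone (1.2 equiv)
Product: 11 sarothralin, via Mannich base 9 (not isolated), via ene-trione 10 (not isolated)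
Conditions: CH2(NMe2)2 (1.0 equiv), MeCN, 0 °C, 30 min; then 5, 45 °C, Ar sweep; pH 5 phosphate work-up
Reagents that add atoms: bis(dimethylamino)methane, CN(C)CN(C)C
Why: Mannich reaction of the vinylogous acid 8 (which protonates the aminal itself) gives 9, E1cB loss of dimethylamine gives the ene-trione 10, and the ammonium phenoxide of 5 adds in a Michael (Friedel–Crafts-type) fashion through C3, the carbon flanked by both free hydroxyls, as in the classical couplings of 2,4-dihydroxy-6-alkoxy acylbenzenes with acylfilicinic acids, while the in-plane prenyloxy group shields C5; no stereocentre is formed.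

## Compound list

1 | phloroglucinol (benzene-1,3,5-triol) | Oc1cc(O)cc(O)c1 | starting material
2 | benzoyl chloride | O=C(Cl)c1ccccc1 | starting material
3 | 2,4,6-trihydroxybenzophenone | O=C(c1ccccc1)c1c(O)cc(O)cc1O | intermediate
4 | tert-butyl (2-methylbut-3-en-2-yl) carbonate | C=CC(C)(C)OC(=O)OC(C)(C)C | starting material
5 | [2,4-dihydroxy-6-(3-methylbut-2-enyloxy)phenyl](phenyl)methanone | CC(C)=CCOc1cc(O)cc(O)c1C(=O)c1ccccc1 | intermediate
6 | isobutyryl chloride (2-methylpropanoyl chloride) | CC(C)C(Cl)=O | starting material
7 | 2-methyl-1-(2,4,6-trihydroxyphenyl)propan-1-one | CC(C)C(=O)c1c(O)cc(O)cc1O | intermediate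
8 | norflavesone, 3,5-dihydroxy-6,6-dimethyl-2-(2-methylpropanoyl)cyclohexa-2,4-dien-1-one | CC(C)C(=O)C1=C(O)C=C(O)C(C)(C)C1=O | intermediate
9 | Mannich base, 4-[(dimethylamino)methyl]-3,5-dihydroxy-6,6-dimethyl-2-(2-methylpropanoyl)cyclohexa-2,4-dien-1-one | CC(C)C(=O)C1=C(O)C(CN(C)C)=C(O)C(C)(C)C1=O | intermediate (not isolated)
10 | ene-trione, 5-hydroxy-2,2-dimethyl-6-methylidene-4-(2-methylpropanoyl)cyclohex-4-ene-1,3-dione | CC(C)C(=O)C1=C(O)C(=C)C(=O)C(C)(C)C1=O | intermediate (not isolated)
11 | sarothralin, (2,4-dihydroxy-3-{[2,6-dihydroxy-3,3-dimethyl-5-(2-methylpropanoyl)-4-oxocyclohexa-1,5-dien-1-yl]methyl}-6-(3-methylbut-2-enyloxy)phenyl)(phenyl)methanone | CC(C)=CCOc1cc(O)c(CC2=C(O)C(C)(C)C(=O)C(C(=O)C(C)C)=C2O)c(O)c1C(=O)c1ccccc1 | target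

## Step count and risks

Total steps: 5. Longest linear sequence: 3 (1 → 3 → 5 → 11, or 1 → 7 → 8 → 11).

The three steps most likely to fail:

**Step 2 (new copper etherification).** Possible failures are leakage to the para ether, C-allylation of the electron-rich ring, and a second prenylation of the remaining ortho hydroxyl; the 1.5-fold excess of 3 is there to limit the last of these. The fallback uses known protecting-group chemistry and sets out from 3. TIPSCl/imidazole in DMF at 0 °C silylates the most acidic, unhindered para hydroxyl to give [2,6-dihydroxy-4-(triisopropylsilyloxy)phenyl](phenyl)methanone F1. Prenyl bromide/K2CO3 in acetone at 40 °C then alkylates the one ortho hydroxyl that is not hydrogen-bonded to the ketone and stops there, giving [2-hydroxy-6-(3-methylbut-2-enyloxy)-4-(triisopropylsilyloxy)phenyl](phenyl)methanone F2. TBAF/AcOH in THF at 0 °C removes the silyl group and the route is rejoined at 5.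

**Step 4 (dearomative dimethylation).** Mono-, tri- and O-methylated by-products typically hold the yield near 40%. The fallback is a blocking-group approach that sets out from 1. Ac2O/BF3·OEt2 gives 2,4-diacetylphloroglucinol F3, whose single free ring carbon is the only site left for C-methylation. MeI/NaOMe in MeOH therefore gives 2,4-diacetyl-3,5-dihydroxy-6,6-dimethylcyclohexa-2,4-dien-1-one F4 cleanly. Hot 80% aqueous H2SO4 removes both acetyl groups to give filicinic acid (3,5-dihydroxy-4,4-dimethylcyclohexa-2,5-dien-1-one) F5. C-acylation of F5 with isobutyryl chloride 6 and AlCl3 in PhNO2 rejoins the route at 8.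

**Step 5 (methylene coupling).** Possible failures are self-coupling of 8 to the methylene-bis homodimer, attack through C5 of 5, and double alkylation of 5. The fallback reverses the roles of the partners and sets out from 5. Phenolic Mannich reaction with aqueous formaldehyde and dimethylamine in EtOH at rt gives [3-[(dimethylamino)methyl]-2,4-dihydroxy-6-(3-methylbut-2-enyloxy)phenyl](phenyl)methanone F6, an isolable amine from which any C5 regioisomer is removed by acid–base extraction and chromatography. Heating F6 with 8 in toluene at 90 °C (well below the Claisen threshold of the prenyl ether) expels dimethylamine to give the ortho-quinone methide 4-benzoyl-5-hydroxy-6-methylidene-3-(3-methylbut-2-enyloxy)cyclohexa-2,4-dien-1-one F7. The enol of 8 traps F7 at its only free carbon, and the route is rejoined at 11.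

## Further compounds

F1 | step 2 | [2,6-dihydroxy-4-(triisopropylsilyloxy)phenyl](phenyl)methanone | CC(C)[Si](Oc1cc(O)c(C(=O)c2ccccc2)c(O)c1)(C(C)C)C(C)C
F2 | step 2 | [2-hydroxy-6-(3-methylbut-2-enyloxy)-4-(triisopropylsilyloxy)phenyl](phenyl)methanone | CC(C)=CCOc1cc(O[Si](C(C)C)(C(C)C)C(C)C)cc(O)c1C(=O)c1ccccc1
F3 | step 4 | 2,4-diacetylphloroglucinol, 1,1'-(2,4,6-trihydroxy-1,3-phenylene)di(ethan-1-one) | CC(=O)c1c(O)cc(O)c(C(C)=O)c1O
F4 | step 4 | 2,4-diacetyl-3,5-dihydroxy-6,6-dimethylcyclohexa-2,4-dien-1-one | CC(=O)C1=C(O)C(C(C)=O)=C(O)C(C)(C)C1=O
F5 | step 4 | filicinic acid, 3,5-dihydroxy-4,4-dimethylcyclohexa-2,5-dien-1-one | CC1(C)C(O)=CC(=O)C=C1O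
F6 | step 5 | [3-[(dimethylamino)methyl]-2,4-dihydroxy-6-(3-methylbut-2-enyloxy)phenyl](phenyl)methanone | CN(C)Cc1c(O)cc(OCC=C(C)C)c(C(=O)c2ccccc2)c1O
F7 | step 5 | 4-benzoyl-5-hydroxy-6-methylidene-3-(3-methylbut-2-enyloxy)cyclohexa-2,4-dien-1-one | C=C1C(=O)C=C(OCC=C(C)C)C(C(=O)c2ccccc2)=C1O
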